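A small charge of Q, 0.20 M, gives X and E within minutes, and I want to know how E stands against X at a moment earlier than my first reading and at one later than my last.

| setting | amber | violet | flask |
|---|---|---|---|
| Q | 0.20 M | 0.30 M | 0.20 M |
| remark | the very flask that is asked about, followed so far | run made earlier |  |
| time |  |  | 20 min |

- amber (time / min: E / %, X / %): 0.333: 21.2, 51.1; 0.500: 22.6, 59.5; 0.833: 24.5, 63.0; 1.33: 26.8, 64.1; 2.50: 26.9, 64.3; 4.00: 26.3, 65.2
- violet (time / min: E / %, X / %): 0.667: 24.3, 58.9; 1.00: 24.6, 62.5; 2.00: 24.7, 63.4; 3.00: 23.9, 62.3; 5.00: 25.4, 61.8; 8.00: 23.5, 64.5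

(each reading ± 1 percentage point)

* share of E in E plus X at 0.80 s
* share of E in E plus X at 20 min

- a reading or a percentage of X counts all its forms, free or not

I fold the amber readings into one number, the split ratio b, summed E over summed X, 0.404, which is the selectivity factor of two parallel paths: like a fixed divider, two paths of one order with no return keep this ratio at every moment, so my share of E is b/(1+b), 28.8%, at both asked times. To test whether one number is enough, I take the first amber reading, which gives 0.415, the last, which gives 0.403, and the violet run at 0.30 M, which gives 0.392; these differ by no more than the scatter allows.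

The forecast says 28.5% (25% to 32%) at 0.80 s and 28.5% (26.5% to 30.5%) at 20 min, seeing “no trend with time, conversion or starting concentration”; my figure lies 0.30 percentage points above it.

The flask gives a share of E of 28.5% at 0.80 s and 28.2% at 20 min, the later share being a ratio of E to X of 0.393 against the 0.404 that I read as b from the amber readings.

    Q ⇌ X (K = 2.58, k = 0.0543 /s)
    Q ⇌ E (K = 45.5, k = 0.0215 /s)
    2 Q → Z (k = 0.0377 /M/s)
    L ⇌ X, rate k4*(cs4 - [X]) while solid is left; crystals form when [X] > cs4 (solubility = 2.70 mM, k = 0.662 /s)

At 20.0 min the flask holds X at 64.9%, of which crystals L are 63.6%. A neighbour charged with 0.050 M of Q gives a share of E of 28.5% at 0.80 s, close to the 28.8% from b, but at 20 min its ratio of E to X is 1.10, more than b, and its share of E is 52.5%.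

The runs were generated by integration for an exercise; noise was put on by code.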